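A one-step world needs a single number: substrate lost equals open intermediate gained, and the flask is described by how far the step has run. I want to know how far these flasks depart from that world.

| flask | substrate | partner | reagent | temperature | remark | time |
|---|---|---|---|---|---|---|
| amber | 0.34 M | 0.35 equiv (in portions, 4) | 3 equiv | 79 °C | run made earlier; portions every 2.0 min |  |
| red | 0.34 M | 0.52 equiv (in portions, 4) | 3 equiv | 120 °C | run made earlier; portions every 2.0 min |  |
| blue | 0.68 M | 0.70 equiv (in portions, 4) | 3 equiv | 79 °C | run made earlier; portions every 2.0 min |  |
| Wednesday's | 0.34 M | 0.700 equiv (in portions, 4) | 3.00 equiv | 60 °C | the portions of partner follow each other after 2.0 min, the first at the start | 30 min |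
| Thursday's | 0.34 M | 0.700 equiv (in portions, 4) | 3.00 equiv | 135 °C | the portions of partner follow each other after 2.0 min, the first at the start | 30 min |
| Sunday's | 0.34 M | 0.700 equiv (in portions, 4) | 3.00 equiv | 110 °C | the portions of partner follow each other after 2.0 min, the first at the start | 30 min |
| Monday's | 0.34 M | 0.700 equiv (in portions, 4) | 3.00 equiv | 85 °C | the portions of partner follow each other after 2.0 min, the first at the start | 30 min |

amber run (percent of the substrate charged)

| time / min | open intermediate / % | target / % | substrate / % |
|---|---|---|---|
| 0.500 | 0 | 0 | 98.7 |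
| 0.833 | 0.2 | 0.7 | 100.6 |
| 1.33 | 0.3 | 0 | 99.1 |
| 2.00 | 2.3 | 0.5 | 98.1 |
| 3.00 | 2.5 | 0.8 | 99.3 |
| 5.00 | 2.5 | 1.6 | 99.1 |
| 8.00 | 4.3 | 0.4 | 94.5 |

red run (percent of the substrate charged)

| time / s | open intermediate / % | target / % | substrate / % |
|---|---|---|---|
| 10.0 | 1.2 | 0 | 99.2 |
| 15.0 | 2.0 | 0.9 | 97.5 |
| 25.0 | 3.5 | 0 | 95.4 |
| 30.0 | 4.1 | 0 | 94.7 |
| 50.0 | 6.1 | 0.7 | 90.7 |
| 60.0 | 9.4 | 0 | 89.6 |

blue run (percent of the substrate charged)

| time / min | open intermediate / % | target / % | substrate / % |
|---|---|---|---|
| 1.50 | 2.5 | 1.1 | 97.7 |
| 3.00 | 4.7 | 0.6 | 96.1 |
| 4.00 | 3.6 | 0 | 95.8 |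
| 6.00 | 5.6 | 0 | 94.2 |
| 8.00 | 8.0 | 0.1 | 90.7 |

(each reading ± 1 percentage point)

- a reading or a percentage of target counts all its forms, free or not

1. which flask leads in amount of open intermediate, in percent of the substrate charged ("all alike" within 1.5 percentage points) (Wednesday's / Thursday's / Sunday's / Monday's / all alike)
2. how much open intermediate is there at the end, in percent of the substrate charged: Wednesday's
3. how much open intermediate is there at the end, in percent of the substrate charged: Thursday's
4. how much open intermediate is there at the end, in percent of the substrate charged: Sunday's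
5. how much open intermediate is there at the end, in percent of the substrate charged: Monday's

I start with the step itself. I treat substrate loss as first-order with a fixed constant, which is a simplification, since it takes reagent as steady and the readings do not show reagent. Amber's last reading gives 0.00707 min⁻¹ and red's gives 0.110 min⁻¹. Laying the logarithm straight between their temperatures, which is crude, gives Sunday's 0.0563 min⁻¹, so my estimate of the conversion of Sunday's at the end is 81.5%.

Now I divide one rate by the other, and time drops out. Open intermediate gained per substrate lost, pooled over the last readings of the three runs, is a keep of 0.861, a reading resting on points that each scatter by 1 percentage point. Multiplying gives Sunday's 70.2%.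

That product is the weak link, since the keep was read at low conversion and is being stretched far beyond it. So I reforge it. I assume the shortfall of the keep grows in proportion to the open intermediate standing. Then the gain stops at a ceiling, the level of open intermediate at which drain equals supply, and the readings put it at 26.0%. The amount approaches this ceiling exponentially with conversion, and Sunday's comes to 24.9%. That is my number.

The forecast differs. It names Sunday's as leader too, but puts Sunday's at 48% (28% to 72%), higher than mine. It gives Wednesday's 3.3%, Monday's 21% and Thursday's 20%, expecting that last flask to be one that “is largely drained”.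

The flasks end at 3.53% for Wednesday's, 5.07% for Thursday's, 23.2% for Sunday's and 20.1% for Monday's, so Sunday's leads.

    substrate + reagent → open intermediate (k = 0.0515 L mol⁻¹ min⁻¹, Ea = 80.0 kJ mol⁻¹)
    reagent + partner → second intermediate (k = 0.116 L mol⁻¹ min⁻¹, Ea = 101 kJ mol⁻¹)
    open intermediate + second intermediate → target (k = 0.133 L mol⁻¹ min⁻¹, Ea = 81.0 kJ mol⁻¹)
    2 open intermediate → homo product (k = 0.247 L mol⁻¹ min⁻¹, Ea = 65.0 kJ mol⁻¹)
    crystals ⇌ target, rate k5*(cs5 - [target]) while solid is left; crystals form when [target] > cs5 (solubility = 26.0 mM, k = 2.24 min⁻¹)
    partner + target → over-reaction product (k = 0.328 L mol⁻¹ min⁻¹, Ea = 87.0 kJ mol⁻¹)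
    (constants at 110 °C)

Sunday's has converted 68.0%, and at that conversion the ceiling curve gives 24.1% against the 23.2% found. The drain behind the ceiling shows plainly in Thursday's: without the path to homo product, that flask holds 38.0% instead of 5.07%, the largest single effect. Wednesday's, left for 300 min, has converted 28.4%. There the curve gives 17.3%, less than the flask, which holds 22.5%.

Readings and results were generated by integration from invented constants; the scatter is artificial.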